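## Structural features

The target is a 5,7-dihydroxyflavone (rings A and C). Its ring B is the benzo ring of a 2,3-dihydrobenzofuran, and flavone C2 is bonded to benzofuran C5, para to the ring oxygen O1. Benzofuran C7, ortho to O1, carries a prenyl chain. C2 carries a 2-hydroxypropan-2-yl group and C3 a secondary benzylic hydroxyl. C2 and C3 are the only stereocentres; they are adjacent, both R, and the C3 hydroxyl and the C2 side chain lie on opposite faces (trans). The most fragile site is the C3 carbinol, because ionisation there leads to an aromatic benzofuran, either by loss of the C2 proton or by Grob-type loss of acetone. The prenyl alkene is sensitive to acid, to oxidants and to excited carbonyl groups. The flavone half is routine. The real difficulty is to place the trans 2,3-dioxygenated pair, in one absolute sense, on a ring that tends to aromatise and stands next to a tertiary alcohol. The key step exploits the chain O–C3–C2–CMe2–O. The two hydroxyl oxygens are 1,3-related through C2, so a single oxygen can bridge C3 and CMe2 as an oxetane cis-fused to the dihydrofuran along C2–C3. A retro-[2+2] then reveals an aryl aldehyde (C3=O) ortho to an aryl enol ether (O1–C2=CMe2).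

## Logic of the disconnections

**20 to 18.** The O1–C2 bond of ring C is cut, the C2=C3 double bond is formally rehydrated, and the two dihydrofuran hydroxyls are re-masked as silyl ethers. This heteroatom bond forms by itself once a ring A phenol and the aryl ketone sit in one chain, so ring C needs no construction of its own. The gain is one ring fewer and an open chain with two clearly different halves. The forward step must close, dehydrate and desilylate in acid weak enough that C3–OH does not ionise and the prenyl group is not hydrated.

**18 to 14 and 15.** The C–C bond between the ring B acyl carbon and the central methylene (the future flavone C2–C3 bond) is cut. This is the only cut that separates the stereodefined half from an achiral, purchasable half, so the route becomes convergent at a late stage. The forward step is a C-acylation in excess amide base. It therefore needs both hydroxyls of 14 masked and an acyl donor made without free HCl.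

**14 to 12 to 11.** Only O–Si and O–CH3 bonds change; no skeletal bond is cut. The ester is hydrolysed before silylation so that no silyl ether has to survive hydroxide. The forward steps need one reagent that silylates a secondary and a tertiary hydroxyl together, and a silyl ester that falls off selectively.

**11 to 10.** No bond is cut; the single enantiomer is traced back to the racemate. A chiral Lewis acid on the formyl oxygen is not relied on. It would tie up the oxygen lone pair that gives the aldehyde its n,π* reactivity, and it would steer the excited state toward arene–alkene chemistry. The gain is that the two steps before this point need only relative stereocontrol. The demand is a resolving agent that distinguishes the two C3 carbinols and leaves the tertiary alcohol and the ester alone.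

**10 to 9.** The C3–OH bond is cut and C3 is joined to the tertiary oxygen. The trans diol thus becomes a cis-fused oxetane with the opposite configuration at C3. This cut turns a trans relationship, which is hard to set directly, into a cis ring fusion that is geometrically enforced. The forward step needs water to attack C3 and not CMe2, with inversion, and faster than the ring aromatises.

**9 to 7.** C2–C3 and O–CMe2 are cut together. Two rings, two skeletal bonds and both stereocentres vanish, and a flat, achiral tetrasubstituted benzene remains. The forward step needs an excited aldehyde that adds to the neighbouring enol ether in the fused orientation and ignores the prenyl alkene.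

**7 to 5 and 6.** The O1–C(vinyl) bond is cut. This keeps the acid-sensitive enol ether out of all earlier steps and uses a C4 vinyl halide with no alkene geometry to control. The forward step needs C(sp2)–O coupling on a hindered, electron-poor phenol.

**5 to 3.** The aryl–CHO bond is cut. The phenol directs formylation to its only free ortho position. The forward step needs conditions that tolerate the prenyl group and the ester.

**3 to 1 and 2.** The aryl–CH2 bond of the prenyl group is cut. Cross-coupling replaces direct C-prenylation, which is unreliable on an acceptor-substituted phenol. It is placed before the aldehyde exists because allylic boronates add to aldehydes. The forward step needs bond formation at the unsubstituted end of the prenyl unit.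

## Other disconnections considered

**Alternative 1:**
- **Cut.** The cut is at O1–C2 of the dihydrofuran and at the tertiary C–OH bond, and O1 is reconnected to CMe2. This leads to the trans (3S,4R)-3-hydroxy-4-(triethylsilyloxy)-2,2-dimethylchroman A2. A2 would come from the flavone-bearing 2,2-dimethylchromene A1 by asymmetric epoxidation, hydrolysis at the benzylic carbon and silylation of the benzylic hydroxyl.
- **Forward key step.** The C3 hydroxyl of A2 is triflated. The C2–O1 bond, antiperiplanar to the equatorial leaving group, shifts to C3 with inversion. Water then captures the tertiary cation and gives the tris-silylated target A3.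
- **In favour.** The absolute configuration would come from a Mn(salen)Cl-type epoxidation of a cis-disubstituted chromene double bond, a favourable substrate class. On this point the alternative is clearly better than the chosen plan, which gives up half of its material in a resolution. The benzylic oxygen is already silylated when cationic character develops, which is at least equal to the chosen plan in protecting C3.
- **Against.** O1 lies para to the electron-poor chromone and is therefore a weak migrating group, so hydride shift from C4 or elimination can compete. The oxidant must choose the chromene alkene over the prenyl alkene. Two secondary hydroxyls must be told apart. A1 needs its own chromene synthesis on a ring that already carries the prenyl group.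
- **Comparison.** Both plans depend on one clean inversion. The chosen plan makes two rings and two skeletal bonds in one operation from a precursor three steps from commercial material. This alternative only reshapes an existing ring and would probably be somewhat longer.

**Alternative 2:**
- **Cut.** The cut is the C4a–C8a bond of ring A, which leads to the methyl 9-aryl-3,5,7-trioxonon-8-enoate A4.
- **Forward key step.** Mg(OMe)2 in methanol folds the chain so that C6 attacks the ester carbon C1. Enolisation then gives the 2',4',6'-trihydroxychalcone A5.
- **In favour.** The logic is biomimetic, the base is mild, and ring A appears with free phenols. In needing no ring A protection it is the equal of the chosen plan.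
- **Against.** It addresses none of the stereochemical difficulty, since ring B must already be complete. It builds a ring that can be bought as 15. A4 is a labile polyketo ester open to aldol closure, pyranone formation and conjugate addition. A5 still needs an oxidative cyclisation to reach the flavone level, with an oxidant that must spare the prenyl group.
- **Comparison.** The chosen plan reaches the flavone oxidation level directly from a carboxylic acid and is shorter. This alternative adds steps without simplifying the hard part.

**Alternative 3:**
- **Cut.** The cut is the C3a–C3 bond, which leads to the (S)-configured α-aryloxy aldehyde bearing an ortho iodide, A6. Its C2 stereocentre would derive from a Sharpless asymmetric epoxidation of an allylic alcohol.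
- **Forward key step.** CrCl2 with catalytic NiCl2 converts the aryl iodide into an arylchromium species that adds to the tethered aldehyde. This gives the trans 3-hydroxy dihydrobenzofuran A7.
- **In favour.** Every reaction type is known, the method tolerates the ester and the prenyl group, and the absolute configuration comes from a reliable catalytic reaction. In precedent and in enantiocontrol this alternative is better than the chosen plan. A7 is the tertiary silyl ether of 11, so the endgame would be the same, which makes the two plans equal there.
- **Against.** A6 is configurationally fragile, being enolisable and open to β-elimination of the silyloxy group. The ether bond to a secondary carbon next to a quaternary centre must be made from a hindered, electron-poor iodophenol. The trans selectivity of the five-membered closure rests on 1,2-induction that is not assured. Chromium is needed in stoichiometric amount, and the two ortho positions of the phenol must be differentiated as iodide and prenyl.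
- **Comparison.** A7 would probably need more steps than the six that lead to 11. Those steps would carry less mechanistic risk, so the choice is between brevity with bond-forming efficiency and reliability.

Key step: step 4

Assumption: steps 4 and 5 are planned in the racemic series (9 and 10 are drawn as the enantiomer that is carried on), and the lipase of step 6 is taken to follow the empirical size rule for secondary alcohols with the fused arene as the large group, so that the (2S,3S) alcohol is acylated and (2R,3R)-11 stays free.

## Steps

Step 1
Reactants: 1 methyl 4-hydroxy-3-iodobenzoate; 2 prenylboronic acid pinacol ester [4,4,5,5-tetramethyl-2-(3-methylbut-2-en-1-yl)-1,3,2-dioxaborolane]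
Product: 3 methyl 4-hydroxy-3-(3-methylbut-2-en-1-yl)benzoate
Conditions: 2 (1.5 equiv), PdCl2(dppf) (5 mol %), K3PO4 (3 equiv), THF–H2O 9:1, 65 °C
Reagents that add atoms: none
Why: Suzuki–Miyaura coupling of an aryl iodide with an allylic boronate; the aryl(η3-prenyl)palladium intermediate should reductively eliminate at its unsubstituted terminus under the chelating diphosphine and give the linear prenyl arene. The step precedes formylation because allylic boronates add to aldehydes.

Step 2
Reactants: 3 methyl 4-hydroxy-3-(3-methylbut-2-en-1-yl)benzoate
Product: 5 methyl 3-formyl-4-hydroxy-5-(3-methylbut-2-en-1-yl)benzoate, via hydroxymethyl phenol 4 (not isolated)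
Conditions: MgCl2 (3 equiv), Et3N (4 equiv), (CH2O)n (7 equiv), MeCN, reflux; cold 1 M HCl
Reagents that add atoms: formaldehyde (as paraformaldehyde), C=O
Why: Casnati–Skattebøl ortho-formylation; the magnesium phenoxide delivers formaldehyde only to the ortho carbon, of which one is free, and 4 is oxidised in the flask by a second formaldehyde through Oppenauer-type hydride transfer. The ester slows the reaction but does not divert it, and the prenyl group is inert to these mildly basic conditions.

Step 3
Reactants: 5 methyl 3-formyl-4-hydroxy-5-(3-methylbut-2-en-1-yl)benzoate; 6 1-bromo-2-methylprop-1-ene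
Product: 7 methyl 3-formyl-4-(2-methylprop-1-en-1-yloxy)-5-(3-methylbut-2-en-1-yl)benzoate
Conditions: 6 (3 equiv), CuI (15 mol %), N,N-dimethylglycine·HCl (30 mol %), Cs2CO3 (2.5 equiv), 1,4-dioxane, 90 °C, sealed tube, Ar
Reagents that add atoms: none
Why: Ullmann-type C(sp2)–O coupling of a phenol with a vinyl bromide under amino-acid-ligated monovalent copper. The two methyl groups on the distal carbon remove any question of alkene geometry, and the non-enolisable aldehyde and the ester tolerate dry carbonate.

Step 4
Reactants: 7 methyl 3-formyl-4-(2-methylprop-1-en-1-yloxy)-5-(3-methylbut-2-en-1-yl)benzoate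
Product: 9 rac-(2R*,3S*) cis-fused 2,2-dimethyloxetano-dihydrobenzofuran methyl ester (methyl 7-prenyl-2,3-dihydrobenzofuran-5-carboxylate bridged C3–O–CMe2–C2), via triplet 1,4-biradical 8 (not isolated)
Conditions: hν (365 nm LED, Pyrex), PhH (3 mM, Ar-sparged), K2CO3 (solid), 15 °C
Reagents that add atoms: none
Why: Proposed new method: Light near 365 nm excites only the aryl aldehyde, whose n,π* triplet attacks the electron-rich enol ether with its electrophilic oxygen at the CMe2 terminus and gives biradical 8 (benzylic α-oxy radical at C3, α-aryloxy radical at C2); after intersystem crossing the two radical centres couple to form C2–C3. The closest known reaction type is the intermolecular Paternò–Büchi reaction of aromatic aldehydes with enol ethers, which gives 3-alkoxyoxetanes in this same orientation; an intramolecular version across the three-atom tether C3a–C7a–O1 has not been described, although it conforms to the rule of five for tethered [2+2] photocycloadditions. The O–CMe2 bond closes a seven-membered ring by endo attack on the distal alkene carbon, and the transannular C2–C3 coupling then divides that ring into the five-membered dihydrofuran (C3, C3a, C7a, O1, C2) and the four-membered oxetane (C3, O, CMe2, C2). C2 and C3 are set relative to each other by the ring fusion alone, since a bicyclo[3.2.0] frame can only be cis-fused, which gives (2R*,3S*); nothing controls the absolute sense, so 9 forms as a racemate that is resolved in step 6. Regioselectivity is secured by the tether, because the opposite orientation would require a strained bridged bicyclo[3.1.1] skeleton. Chemoselectivity for the enol ether over the prenyl alkene rests on reach (the prenyl chain sits meta to the formyl group) and on high dilution, which suppresses intermolecular attack. The two ortho neighbours twist the O–vinyl bond out of the arene plane, so the oxygen lone pair feeds the alkene and not the arene, the alkene is held over the formyl group and the n,π* character of the aldehyde is kept; the ester is transparent at this wavelength and 9 no longer absorbs. Oxygen is excluded to avoid singlet-oxygen chemistry at both alkenes, and solid K2CO3 scavenges traces of acid.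

Step 5
Reactants: 9 rac-(2R*,3S*) cis-fused oxetano-dihydrobenzofuran methyl ester
Product: 10 rac-methyl (2R*,3R*)-3-hydroxy-2-(2-hydroxypropan-2-yl)-7-(3-methylbut-2-en-1-yl)-2,3-dihydrobenzofuran-5-carboxylate (trans)
Conditions: H2SO4 (0.05 M), THF–H2O 1:1, 0 °C to rt; NaHCO3 quench
Reagents that add atoms: water, O
Why: Acid-catalysed nucleophilic opening of a 2-aryloxetane at its benzylic carbon; ring strain and donation from the ortho oxygen O1 weaken C3–O more than the tertiary CMe2–O bond, and water enters anti to the leaving oxygen with inversion, turning (2R*,3S*) into trans (2R*,3R*). The attacked face is also the open one opposite the C2 side chain, so a looser ion-pair-like transition state should lead to the same trans diol. A water-rich medium and dilute acid keep capture ahead of proton loss from C2 and spare the prenyl group and the ester.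

Step 6
Reactants: 10 rac-trans diol methyl ester
Product: 11 methyl (2R,3R)-3-hydroxy-2-(2-hydroxypropan-2-yl)-7-(3-methylbut-2-en-1-yl)-2,3-dihydrobenzofuran-5-carboxylate
Conditions: lipase from Burkholderia cepacia (immobilised), vinyl acetate (3 equiv), MTBE, 35 °C, stopped just past half conversion; chromatography
Reagents that add atoms: none
Why: Lipase-catalysed acylative kinetic resolution of a cyclic benzylic secondary alcohol; the tertiary alcohol and the benzoate ester are not substrates. By the empirical size rule the (3S) carbinol should be acetylated, so (2R,3R)-11 remains as the free alcohol, and running slightly past half conversion favours its enantiomeric purity. No stereocentre is made here; the absolute configuration of C2 and C3 is selected.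

Step 7
Reactants: 11 methyl (2R,3R)-diol ester
Product: 12 (2R,3R)-3-hydroxy-2-(2-hydroxypropan-2-yl)-7-(3-methylbut-2-en-1-yl)-2,3-dihydrobenzofuran-5-carboxylic acid
Conditions: LiOH·H2O (4 equiv), THF–MeOH–H2O 2:1:1, 45 °C; 1 M HCl to pH 4, 0 °C
Reagents that add atoms: lithium hydroxide, [Li+].[OH-]
Why: Ordinary acyl-oxygen saponification of a methyl benzoate, done before silylation so that no silyl ether meets hydroxide. Neither stereocentre carries an acidic hydrogen, so C2 and C3 are untouched.

Step 8
Reactants: 12 (2R,3R)-diol acid
Product: 14 (2R,3R)-3-(triethylsilyloxy)-2-[2-(triethylsilyloxy)propan-2-yl]-7-(3-methylbut-2-en-1-yl)-2,3-dihydrobenzofuran-5-carboxylic acid, via tris(triethylsilyl) silyl ester 13 (not isolated)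
Conditions: Et3SiOTf (3.6 equiv), 2,6-lutidine (5 equiv), CH2Cl2, −78 to 0 °C; then THF–H2O, rt
Reagents that add atoms: triethylsilyl triflate, CC[Si](CC)(CC)OS(=O)(=O)C(F)(F)F
Why: A silyl triflate with a hindered pyridine silylates the secondary hydroxyl, the tertiary hydroxyl and the acid in one operation at low temperature, without ionising C3. The silyl ester in 13 is far more labile than the two silyl ethers and is hydrolysed by the aqueous stir at near-neutral pH.

Step 9
Reactants: 14 bis(triethylsilyl) acid; 15 2,4,6-trihydroxyacetophenone (dried)
Product: 18 1-{(2R,3R)-3-(triethylsilyloxy)-2-[2-(triethylsilyloxy)propan-2-yl]-7-prenyl-2,3-dihydrobenzofuran-5-yl}-3-(2,4,6-trihydroxyphenyl)propane-1,3-dione, via acid chloride 16 (not isolated), via tetralithium polyanion 17 (not isolated)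
Conditions: (a) 14, Me2C=C(Cl)NMe2 (1.1 equiv), CH2Cl2, 0 °C to rt, then THF; (b) 15 (1.1 equiv), LiN(SiMe3)2 (5.5 equiv), THF, −78 to −10 °C; (c) 16 into 17, −78 °C to rt; AcOH quench
Reagents that add atoms: none
Why: The chloroenamine makes the acid chloride without free HCl, so the silyl ethers survive. Claisen-type C-acylation of the fully deprotonated polyhydroxyacetophenone is the intermolecular counterpart of the Baker–Venkataraman aroyl transfer; the enolate carbon is the most nucleophilic site, and any O-aroyl ester formed is carried to the same diketone by that transfer under the excess base. Ring A needs no protecting group.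

Step 10
Reactants: 18 bis(triethylsilyl) 1,3-diketone
Product: 20 5,7-dihydroxy-2-[(2R,3R)-3-hydroxy-2-(2-hydroxypropan-2-yl)-7-(3-methylbut-2-en-1-yl)-2,3-dihydrobenzofuran-5-yl]-4H-chromen-4-one, via 2-hydroxyflavanone hemiketal 19 (not isolated)
Conditions: AcOH–THF–H2O 3:1:1, rt then 55 °C
Reagents that add atoms: none
Why: Aqueous acetic acid cleaves both triethylsilyl ethers, and the 2,4,6-trihydroxyphenyl diketone closes through either equivalent ortho phenol to hemiketal 19, which loses water to the 4-pyranone (acid-catalysed cyclodehydration, the last stage of the Baker–Venkataraman flavone synthesis). With water as the only nucleophile, a reversible ionisation at C3 would be degenerate and would return the trans alcohol. The weak acid should leave the prenyl group alone, and C2 and C3 are not touched.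

## Compound list

1 | methyl 4-hydroxy-3-iodobenzoate | COC(=O)c1ccc(O)c(I)c1 | starting material
2 | prenylboronic acid pinacol ester | CC(C)=CCB1OC(C)(C)C(C)(C)O1 | starting material
3 | methyl 4-hydroxy-3-(3-methylbut-2-en-1-yl)benzoate | CC(C)=CCc1cc(C(=O)OC)ccc1O | intermediate
4 | methyl 4-hydroxy-3-(hydroxymethyl)-5-(3-methylbut-2-en-1-yl)benzoate (present as its magnesium salt, not isolated) | CC(C)=CCc1cc(C(=O)OC)cc(CO)c1O | intermediate
5 | methyl 3-formyl-4-hydroxy-5-(3-methylbut-2-en-1-yl)benzoate | CC(C)=CCc1cc(C(=O)OC)cc(C=O)c1O | intermediate
6 | 1-bromo-2-methylprop-1-ene | CC(C)=CBr | starting material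
7 | methyl 3-formyl-4-(2-methylprop-1-en-1-yloxy)-5-(3-methylbut-2-en-1-yl)benzoate | CC(C)=CCc1cc(C(=O)OC)cc(C=O)c1OC=C(C)C | intermediate
8 | triplet 1,4-biradical with the O–CMe2 bond formed and radical centres at C2 and C3 (not isolated) | CC(C)=CCc1cc(C(=O)OC)cc2c1O[CH]C(C)(C)O[CH]2 | intermediate
9 | rac-(2R*,3S*) cis-fused 2,2-dimethyloxetano-dihydrobenzofuran methyl ester, oxetane oxygen on C3 and CMe2 on C2, 7-prenyl, 5-CO2Me (racemate, drawn as the 2R,3S enantiomer) | CC(C)=CCc1cc(C(=O)OC)cc2c1O[C@@H]3[C@H]2OC3(C)C | intermediate
10 | rac-methyl (2R*,3R*)-3-hydroxy-2-(2-hydroxypropan-2-yl)-7-prenyl-2,3-dihydrobenzofuran-5-carboxylate (racemate, drawn as the 2R,3R enantiomer) | CC(C)=CCc1cc(C(=O)OC)cc2c1O[C@@H](C(C)(C)O)[C@@H]2O | intermediate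
11 | methyl (2R,3R)-3-hydroxy-2-(2-hydroxypropan-2-yl)-7-prenyl-2,3-dihydrobenzofuran-5-carboxylate (single enantiomer) | CC(C)=CCc1cc(C(=O)OC)cc2c1O[C@@H](C(C)(C)O)[C@@H]2O | intermediate
12 | (2R,3R)-3-hydroxy-2-(2-hydroxypropan-2-yl)-7-prenyl-2,3-dihydrobenzofuran-5-carboxylic acid | CC(C)=CCc1cc(C(=O)O)cc2c1O[C@@H](C(C)(C)O)[C@@H]2O | intermediate
13 | triethylsilyl (2R,3R)-3-(triethylsilyloxy)-2-[2-(triethylsilyloxy)propan-2-yl]-7-prenyl-2,3-dihydrobenzofuran-5-carboxylate (not isolated) | CC(C)=CCc1cc(C(=O)O[Si](CC)(CC)CC)cc2c1O[C@@H](C(C)(C)O[Si](CC)(CC)CC)[C@@H]2O[Si](CC)(CC)CC | intermediate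
14 | (2R,3R)-3-(triethylsilyloxy)-2-[2-(triethylsilyloxy)propan-2-yl]-7-prenyl-2,3-dihydrobenzofuran-5-carboxylic acid | CC(C)=CCc1cc(C(=O)O)cc2c1O[C@@H](C(C)(C)O[Si](CC)(CC)CC)[C@@H]2O[Si](CC)(CC)CC | intermediate
15 | 2,4,6-trihydroxyacetophenone | CC(=O)c1c(O)cc(O)cc1O | starting material
16 | acid chloride of 14 (not isolated) | CC(C)=CCc1cc(C(=O)Cl)cc2c1O[C@@H](C(C)(C)O[Si](CC)(CC)CC)[C@@H]2O[Si](CC)(CC)CC | intermediate
17 | tetralithium salt of 15, three phenoxides and the ketone enolate (not isolated) | [Li+].[Li+].[Li+].[Li+].C=C([O-])c1c([O-])cc([O-])cc1[O-] | intermediate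
18 | 1-[(2R,3R)-bis(triethylsilyl)-protected dihydrobenzofuran-5-yl]-3-(2,4,6-trihydroxyphenyl)propane-1,3-dione | CC(C)=CCc1cc(C(=O)CC(=O)c3c(O)cc(O)cc3O)cc2c1O[C@@H](C(C)(C)O[Si](CC)(CC)CC)[C@@H]2O[Si](CC)(CC)CC | intermediate
19 | 2,5,7-trihydroxy-2-[(2R,3R)-diol-dihydrobenzofuran-5-yl]chroman-4-one, hemiketal carbon undefined (not isolated) | CC(C)=CCc1cc(C3(O)CC(=O)c4c(O)cc(O)cc4O3)cc2c1O[C@@H](C(C)(C)O)[C@@H]2O | intermediate
20 | 5,7-dihydroxy-2-[(2R,3R)-3-hydroxy-2-(2-hydroxypropan-2-yl)-7-(3-methylbut-2-en-1-yl)-2,3-dihydrobenzofuran-5-yl]-4H-chromen-4-one | CC(C)=CCc1cc(-c2cc(=O)c3c(O)cc(O)cc3o2)cc2c1O[C@@H](C(C)(C)O)[C@@H]2O | target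

## Step count and least certain steps

Total step count: 10. Longest linear sequence: 10 steps (1 to 20); 15 enters without steps of its own.

**Step 4 (key step, the only step beyond known chemistry).**
- **Likely failure.** The photoreaction may be inefficient. The alkoxy donor may lend the lowest triplet π,π* character, and the biradical may revert to 7. A slow reaction would then leave room for intermolecular attack on the prenyl alkene or for hydrogen abstraction.
- **Fallback.** It uses known chemistry, sets out from 5 and returns at 11, and so bypasses steps 3 to 6 and the resolution.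
  - Phenol 5 is alkylated with chloroacetone (K2CO3, KI, acetone) to methyl 3-formyl-4-(2-oxopropoxy)-5-prenylbenzoate F1.
  - (R)-Proline (30 mol %, DMF, rt) closes F1 by the established 5-enolexo intramolecular aldol reaction. By the accepted enamine model this should give the cis ketol methyl (2R,3S)-2-acetyl-3-hydroxy-7-prenyl-2,3-dihydrobenzofuran-5-carboxylate F2.
  - MeMgBr with CeCl3 (THF, −78 °C) adds to the ketone in preference to the benzoate and gives the cis diol methyl (2R,3S)-3-hydroxy-2-(2-hydroxypropan-2-yl)-7-prenyl-2,3-dihydrobenzofuran-5-carboxylate F3.
  - Mitsunobu inversion (4-nitrobenzoic acid, PPh3, DIAD) gives methyl (2R,3R)-2-(2-hydroxypropan-2-yl)-3-(4-nitrobenzoyloxy)-7-prenyl-2,3-dihydrobenzofuran-5-carboxylate F4.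
  - K2CO3 in MeOH then releases 11.

**Step 5.**
- **Likely failure.** Ionisation may take the place of concerted displacement. Inversion at C3 would then erode, opening at the tertiary carbon with retention at C3 could compete, and the cation could run on to aromatisation by loss of the C2 proton or of acetone. If the oxetane needs stronger acid than planned, hydration of the prenyl alkene becomes competitive.
- **Fallback.** It sets out from 9 and returns at 10.
  - The opening is run without regard to the outcome at C3.
  - The crude diol (10 together with the racemic form of F3) is oxidised at the benzylic carbinol (Dess–Martin periodinane, NaHCO3, CH2Cl2) to rac-methyl 2-(2-hydroxypropan-2-yl)-3-oxo-7-prenyl-2,3-dihydrobenzofuran-5-carboxylate F5.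
  - An Evans–Saksena reduction (Me4NBH(OAc)3, MeCN–AcOH, −20 °C) follows. The boron is bound to the tertiary hydroxyl and delivers hydride on the face of the side chain, so the new hydroxyl ends up trans.
  - The configurational lability of F5 at C2 does no harm because the series is still racemic.
  - Should aromatisation dominate, the detour described for step 4 bypasses this step as well.

**Step 3.**
- **Likely failure.** The coupling may be sluggish. The phenoxide is flanked on both sides, is a weak nucleophile, and can sequester copper as a salicylaldehyde-type chelate, while the volatile bromide is lost on long heating.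
- **Fallback.** It sets out from 5 and returns at 7.
  - O-Alkylation with 3-chloro-2-methylprop-1-ene (K2CO3, NaI, DMF, 50 °C) gives methyl 3-formyl-4-(2-methylallyloxy)-5-prenylbenzoate F6.
  - [Ir(cod)(PMePh2)2]PF6 (activated with H2, THF, rt) moves the 1,1-disubstituted double bond into conjugation with oxygen.
  - The trisubstituted prenyl alkene should be too hindered to be isomerised.

**Step 10.**
- **Likely failure.** The reaction may stall at the hemiketal stage in weak acid. Stronger acid would then be needed, and under it the unmasked C3 carbinol can ionise and the prenyl group can be hydrated.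
- **Fallback.** It sets out from 12 and returns at 20. It separates ring closure from unmasking by using more robust silyl groups.
  - tBuMe2SiOTf and 2,6-lutidine, followed by brief K2CO3 in MeOH–H2O, give (2R,3R)-3-(tert-butyldimethylsilyloxy)-2-[2-(tert-butyldimethylsilyloxy)propan-2-yl]-7-prenyl-2,3-dihydrobenzofuran-5-carboxylic acid F7.
  - Activation and coupling to 17 as in step 9 give the bis(tert-butyldimethylsilyl) 1,3-diketone F8.
  - TsOH·H2O (catalytic, toluene, 60 °C) closes ring C with both silyl ethers in place and gives the bis(tert-butyldimethylsilyl) flavone F9.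
  - Bu4NF buffered with AcOH (THF, rt to 40 °C) frees 20, so the free benzylic alcohol never meets strong acid.

**Step 6.**
- **Likely failure.** The enzyme may discriminate poorly, acylate slowly or prefer the other enantiomer, because the carbinol is flanked on one side by a carbon that bears a quaternary centre.
- **Fallback.** It sets out from 10 and returns at 11.
  - The C3 hydroxyl is esterified with (S)-2-methoxy-2-phenylacetic acid (EDC·HCl, DMAP, CH2Cl2, 0 °C), and the two diastereomeric esters are separated by chromatography or crystallisation.
  - The isomer methyl (2R,3R)-2-(2-hydroxypropan-2-yl)-3-[(S)-2-methoxy-2-phenylacetoxy]-7-prenyl-2,3-dihydrobenzofuran-5-carboxylate F10 is cleaved with K2CO3 in MeOH.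

## Further compounds

F1 | step 4 | methyl 3-formyl-4-(2-oxopropoxy)-5-prenylbenzoate | CC(C)=CCc1cc(C(=O)OC)cc(C=O)c1OCC(C)=O
F2 | step 4 | methyl (2R,3S)-2-acetyl-3-hydroxy-7-prenyl-2,3-dihydrobenzofuran-5-carboxylate | CC(C)=CCc1cc(C(=O)OC)cc2c1O[C@@H](C(C)=O)[C@H]2O
F3 | step 4 | methyl (2R,3S)-3-hydroxy-2-(2-hydroxypropan-2-yl)-7-prenyl-2,3-dihydrobenzofuran-5-carboxylate | CC(C)=CCc1cc(C(=O)OC)cc2c1O[C@@H](C(C)(C)O)[C@H]2O
F4 | step 4 | methyl (2R,3R)-2-(2-hydroxypropan-2-yl)-3-(4-nitrobenzoyloxy)-7-prenyl-2,3-dihydrobenzofuran-5-carboxylate | CC(C)=CCc1cc(C(=O)OC)cc2c1O[C@@H](C(C)(C)O)[C@@H]2OC(=O)c1ccc([N+](=O)[O-])cc1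
F5 | step 5 | rac-methyl 2-(2-hydroxypropan-2-yl)-3-oxo-7-prenyl-2,3-dihydrobenzofuran-5-carboxylate | CC(C)=CCc1cc(C(=O)OC)cc2c1OC(C(C)(C)O)C2=O
F6 | step 3 | methyl 3-formyl-4-(2-methylallyloxy)-5-prenylbenzoate | CC(C)=CCc1cc(C(=O)OC)cc(C=O)c1OCC(C)=C
F7 | step 10 | (2R,3R)-3-(tert-butyldimethylsilyloxy)-2-[2-(tert-butyldimethylsilyloxy)propan-2-yl]-7-prenyl-2,3-dihydrobenzofuran-5-carboxylic acid | CC(C)=CCc1cc(C(=O)O)cc2c1O[C@@H](C(C)(C)O[Si](C)(C)C(C)(C)C)[C@@H]2O[Si](C)(C)C(C)(C)C
F8 | step 10 | bis(tert-butyldimethylsilyl) 1,3-diketone | CC(C)=CCc1cc(C(=O)CC(=O)c3c(O)cc(O)cc3O)cc2c1O[C@@H](C(C)(C)O[Si](C)(C)C(C)(C)C)[C@@H]2O[Si](C)(C)C(C)(C)C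
F9 | step 10 | bis(tert-butyldimethylsilyl) flavone | CC(C)=CCc1cc(-c2cc(=O)c3c(O)cc(O)cc3o2)cc2c1O[C@@H](C(C)(C)O[Si](C)(C)C(C)(C)C)[C@@H]2O[Si](C)(C)C(C)(C)C
F10 | step 6 | methyl (2R,3R)-2-(2-hydroxypropan-2-yl)-3-[(S)-2-methoxy-2-phenylacetoxy]-7-prenyl-2,3-dihydrobenzofuran-5-carboxylate | CC(C)=CCc1cc(C(=O)OC)cc2c1O[C@@H](C(C)(C)O)[C@@H]2OC(=O)[C@@H](OC)c1ccccc1
A1 | alternative 1 | 5,7-bis(tert-butyldimethylsilyloxy)flavone whose ring B is an 8-prenyl-2,2-dimethylchromene | CC(C)=CCc1cc(-c2cc(=O)c3c(O[Si](C)(C)C(C)(C)C)cc(O[Si](C)(C)C(C)(C)C)cc3o2)cc2c1OC(C)(C)C=C2
A2 | alternative 1 | (3S,4R)-3-hydroxy-4-(triethylsilyloxy)-2,2-dimethylchroman derived from A1 | CC(C)=CCc1cc(-c2cc(=O)c3c(O[Si](C)(C)C(C)(C)C)cc(O[Si](C)(C)C(C)(C)C)cc3o2)cc2c1OC(C)(C)[C@@H](O)[C@@H]2O[Si](CC)(CC)CC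
A3 | alternative 1 | tris-silylated target (5,7-bis-TBS, C3-OTES) | CC(C)=CCc1cc(-c2cc(=O)c3c(O[Si](C)(C)C(C)(C)C)cc(O[Si](C)(C)C(C)(C)C)cc3o2)cc2c1O[C@@H](C(C)(C)O)[C@@H]2O[Si](CC)(CC)CC
A4 | alternative 2 | methyl (E)-9-aryl-3,5,7-trioxonon-8-enoate with bis-silylated ring B | CC(C)=CCc1cc(/C=C/C(=O)CC(=O)CC(=O)CC(=O)OC)cc2c1O[C@@H](C(C)(C)O[Si](CC)(CC)CC)[C@@H]2O[Si](C)(C)C(C)(C)C
A5 | alternative 2 | 2',4',6'-trihydroxychalcone with bis-silylated ring B | CC(C)=CCc1cc(/C=C/C(=O)c3c(O)cc(O)cc3O)cc2c1O[C@@H](C(C)(C)O[Si](CC)(CC)CC)[C@@H]2O[Si](C)(C)C(C)(C)C
A6 | alternative 3 | methyl 3-iodo-4-{[(S)-3-methyl-1-oxo-3-(triethylsilyloxy)butan-2-yl]oxy}-5-prenylbenzoate | CC(C)=CCc1cc(C(=O)OC)cc(I)c1O[C@@H](C(C)(C)O[Si](CC)(CC)CC)C=O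
A7 | alternative 3 | methyl (2R,3R)-3-hydroxy-2-[2-(triethylsilyloxy)propan-2-yl]-7-prenyl-2,3-dihydrobenzofuran-5-carboxylate | CC(C)=CCc1cc(C(=O)OC)cc2c1O[C@@H](C(C)(C)O[Si](CC)(CC)CC)[C@@H]2O
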